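A direct plan would add a thioacetal anion to the menthol-derived alkoxybutenolide A1 and benzylate the enolate to reach lactone A2. It would then unmask the aldehyde A3 and add to it the aryl metal made from bromide A4, whose glycerol ether would come from an auxiliary syn aldol; debenzylation would end it. Its weakest steps would be:
- the aryl-metal addition to A3, because the carbinol carbon C7' on lactone C4 would rest on 1,2-induction alone, next to a lactone and an epimerisable centre;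
- the mercury-assisted thioacetal hydrolysis, which would add length and give a labile aldehyde;
- the closing hydrogenolysis, which would have to spare two benzylic alcohols.

The route exploits that the lactone CH2–O carbon C5, raised to the acyl level, turns the exocyclic C4–C7' bond into an aldol bond of an open-chain succinate. C3 is set first by asymmetric hydrogenation of a Stobbe half-ester; the key step is then a magnesium-catalysed anti aldol of succinate imide 11 with aldehyde 25, which already carries the threo glycerol ether on ring B. It joins both halves and sets C4 and C7' under auxiliary control, and reduction of the auxiliary carbonyl closes the lactone last. No aryl metal and no thioacetal appear, C7' comes from the aldol itself, and no hydrogenolysis is run once a benzylic alcohol exists, since only silyl groups remain at the end.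

Key step: step 12

Remarks.
- Numbering: lactone O1, C2 (C=O), C3, C4, C5; C7' is the carbinol carbon on C4; C7'', C8'', C9'' are the glycerol carbons. Ring A is the aryl of the C3 benzyl group, ring B the aryl on C7', ring C the aryl on C7''.
- Abbreviations: TBS = tert-butyldimethylsilyl, TIPS = triisopropylsilyl, TMS = trimethylsilyl. ArB = 4-{[(1S,2S)-1,3-bis(TBS-oxy)-1-[3-methoxy-4-(TIPS-oxy)phenyl]propan-2-yl]oxy}-3-methoxyphenyl.
- Assumption: the facial sense of the rhodium and ruthenium hydrogenation catalysts is taken by analogy with itaconate half-esters and α-alkoxy β-keto esters; the mirror-image ligand would be used if a sense proved opposite.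

Step 1
Reactants: 1 4-(benzyloxy)-3-methoxybenzaldehyde; 2 dimethyl succinate
Product: 4 (E)-4-[4-(benzyloxy)-3-methoxyphenyl]-3-(methoxycarbonyl)but-3-enoic acid, via paraconic ester lactone 3 (not isolated)
Conditions: NaOMe, MeOH, reflux; then 2 M HCl
Reagents that add atoms: none
Why: Stobbe condensation, in which the succinate enolate adds to the aldehyde, the alkoxide closes to lactone 3 and base-induced ring opening gives the E half-ester with the free acid on the CH2 arm (later C5) and the methyl ester on the later C2.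

Step 2
Reactants: 4 the Stobbe half-ester
Product: 6 (3R)-4-(4-hydroxy-3-methoxyphenyl)-3-(methoxycarbonyl)butanoic acid, via benzyl ether 5 (not isolated)
Conditions: [Rh(cod)((S,S)-Et-DuPHOS)]BF4 (1 mol%), NaOMe (0.1 equiv), H2 (5 atm), MeOH, rt; then 10% Pd/C, H2 (1 atm), rt
Reagents that add atoms: none
Why: Carboxylate-directed rhodium-catalysed asymmetric hydrogenation of the itaconate-type half-ester should set C3 as R through the chiral bisphosphine, and hydrogenolysis of the benzyl ether is done here, before any benzylic alcohol exists.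

Step 3
Reactants: 6 the phenol acid
Product: 8 (3R)-4-[3-methoxy-4-(TBS-oxy)phenyl]-3-(methoxycarbonyl)butanoic acid, via silyl ester 7 (not isolated)
Conditions: TBSCl (2.5 equiv), imidazole, DMF, rt; then AcOH–THF–H2O, rt
Reagents that add atoms: tert-butyldimethylsilyl chloride, CC(C)(C)[Si](C)(C)Cl
Why: Silyl ether formation on phenol and acid followed by selective hydrolysis of the far more labile silyl ester leaves the ring A phenol masked by a group that fluoride removes at the end.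

Step 4
Reactants: 8 the silylated acid; 9 (R)-4-benzyl-1,3-oxazolidin-2-one
Product: 11 methyl (2R)-2-[3-methoxy-4-(TBS-oxy)benzyl]-4-[(4R)-4-benzyl-2-oxo-1,3-oxazolidin-3-yl]-4-oxobutanoate, via mixed pivalic anhydride 10 (not isolated)
Conditions: t-BuCOCl, Et3N, THF, −20 °C; then 9, LiCl, −20 °C → rt
Reagents that add atoms: none
Why: N-acylation of the oxazolidinone through the mixed pivalic anhydride places the auxiliary on the C5 carboxyl, attack occurring at the less hindered succinyl carbonyl.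

Step 5
Reactants: 12 4-hydroxy-3-methoxybenzonitrile; 13 ethyl bromoacetate
Product: 14 ethyl 2-(4-cyano-2-methoxyphenoxy)acetate
Conditions: K2CO3, acetone, reflux
Reagents that add atoms: none
Why: Williamson etherification of the acidic phenol forms the C8''–O–aryl bond of ring B at the outset, the nitrile serving as a masked aldehyde that is inert until step 11.

Step 6
Reactants: 15 vanillic acid (4-hydroxy-3-methoxybenzoic acid)
Product: 17 3-methoxy-4-(TIPS-oxy)benzoic acid, via silyl ester 16 (not isolated)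
Conditions: TIPSCl (2.2 equiv), imidazole, DMF, rt; then 1 M HCl, THF, rt
Reagents that add atoms: triisopropylsilyl chloride, CC(C)[Si](Cl)(C(C)C)C(C)C
Why: Exhaustive silylation and selective hydrolysis of the silyl ester (standard silyl protection of a hydroxybenzoic acid) give the ring C acid with a robust aryl silyl ether.

Step 7
Reactants: 14 the aryloxyacetate; 17 the silylated acid
Product: 20 ethyl 2-(4-cyano-2-methoxyphenoxy)-3-[3-methoxy-4-(TIPS-oxy)phenyl]-3-oxopropanoate (racemic), via acid chloride 18 (not isolated), via lithium ester enolate 19 (not isolated)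
Conditions: 17, (COCl)2, DMF (cat.), CH2Cl2, 0 °C → rt, evaporate; 14 (2.1 equiv), LiN(SiMe3)2 (2.1 equiv), THF, −78 °C; add 18, −78 → −30 °C; aq NH4Cl
Reagents that add atoms: none
Why: Claisen-type C-acylation of the lithium ester enolate by the aroyl chloride gives the α-aryloxy β-keto ester, the second equivalent of enolate taking up the acidic proton of the product.

Step 8
Reactants: 20 the racemic β-keto ester
Product: 21 ethyl (2R,3S)-2-(4-cyano-2-methoxyphenoxy)-3-hydroxy-3-[3-methoxy-4-(TIPS-oxy)phenyl]propanoate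
Conditions: [RuCl((R,R)-TsDPEN)(p-cymene)] (1 mol%), HCO2H–Et3N (5:2), CH2Cl2, 30 °C
Reagents that add atoms: none
Why: Noyori-type asymmetric transfer hydrogenation with dynamic kinetic resolution, in which C8'' epimerises through the enol while the catalyst reduces one face of the ketone and the syn (threo) preference of α-alkoxy β-keto esters applies, should set C7'' (catalyst) and C8'' (syn preference) together.

Step 9
Reactants: 21 the syn hydroxy ester
Product: 22 4-{[(1S,2S)-1,3-dihydroxy-1-[3-methoxy-4-(TIPS-oxy)phenyl]propan-2-yl]oxy}-3-methoxybenzonitrile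
Conditions: NaBH4, EtOH–THF, 0 °C → rt
Reagents that add atoms: none
Why: Borohydride reduction of the activated α-aryloxy β-hydroxy ester gives the primary alcohol without touching nitrile, silyl ether or either stereocentre, after which C8'' is no longer acidic.

Step 10
Reactants: 22 the threo diol
Product: 23 4-{[(1S,2S)-1,3-bis(TBS-oxy)-1-[3-methoxy-4-(TIPS-oxy)phenyl]propan-2-yl]oxy}-3-methoxybenzonitrile
Conditions: TBSOTf (2.5 equiv), 2,6-lutidine, CH2Cl2, −78 → 0 °C
Reagents that add atoms: tert-butyldimethylsilyl trifluoromethanesulfonate, CC(C)(C)[Si](C)(C)OS(=O)(=O)C(F)(F)F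
Why: Silyl ether formation with the silyl triflate and a hindered base masks both hydroxyls for the hydride and enolisation steps and keeps the end-game to one fluoride treatment.

Step 11
Reactants: 23 the protected nitrile
Product: 25 4-{[(1S,2S)-1,3-bis(TBS-oxy)-1-[3-methoxy-4-(TIPS-oxy)phenyl]propan-2-yl]oxy}-3-methoxybenzaldehyde (ArB–CHO), via aluminium aldimine 24 (not isolated)
Conditions: i-Bu2AlH (1.5 equiv), toluene, −78 → −20 °C; then aq KNaC4H4O6, 5% aq citric acid, rt
Reagents that add atoms: water, O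
Why: Partial reduction of the aryl nitrile by the aluminium hydride stops at the N-aluminio aldimine 24, whose hydrolysis on work-up gives the aldehyde while silyl and aryl ethers are inert.

Step 12
Reactants: 11 the succinate imide (1.2 equiv); 25 the aldehyde
Product: 28 methyl (2R,3S)-2-[3-methoxy-4-(TBS-oxy)benzyl]-3-[(R)-ArB(TMS-oxy)methyl]-4-[(4R)-4-benzyl-2-oxo-1,3-oxazolidin-3-yl]-4-oxobutanoate, via chloromagnesium Z-enolate 26 (not isolated), via chloromagnesium aldolate 27 (not isolated)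
Conditions: MgCl2 (0.2 equiv), Et3N (2.5 equiv), Me3SiCl (2.0 equiv), EtOAc, rt, 24–48 h; filtration through silica (Et2O)
Reagents that add atoms: chlorotrimethylsilane, C[Si](C)(C)Cl
Why: Soft enolisation of the magnesium-chelated imide by Et3N gives the chelated Z-enolate 26, which adds to the aromatic aldehyde through a boat-like transition state to aldolate 27; silylation of 27 by Me3SiCl frees MgCl2 for turnover and makes the addition irreversible. The closest known reaction type is the magnesium halide-catalysed anti aldol of N-acyloxazolidinones with non-enolisable aromatic aldehydes. No ring is closed; the step forms the C4–C7' bond that joins the two halves. C4 is controlled by the auxiliary, whose benzyl group shields one face of the chelated enolate so that the aldehyde enters from the other, and C7' is controlled by the boat transition state, which places the oxygen and the C3 branch anti; C3 is a spectator. The step needs enolisation at the imide CH2 and not at the ester CH, which the chelation of magnesium by the two imide carbonyls and the lower acidity of the ester secure, and anti over syn addition, which the chelated enolate and the aromatic aldehyde secure. The anti adduct of this facial sense corresponds to 4R,7'R in the target.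

Step 13
Reactants: 28 the silylated aldol adduct
Product: 30 (3R,4R)-3-[3-methoxy-4-(TBS-oxy)benzyl]-4-[(R)-ArB(TMS-oxy)methyl]dihydrofuran-2(3H)-one, via hydroxy ester 29 (not isolated)
Conditions: LiBH4 (1.2 equiv), MeOH (1.2 equiv), THF, 0 °C; aq NH4Cl; then PPTS (cat.), CH2Cl2, rt
Reagents that add atoms: none
Why: Reductive cleavage of the N-acyloxazolidinone (the activated exocyclic carbonyl reacts faster than the methyl ester) gives the C5 alcohol 29, which lactonises onto the C2 ester while the silylated C7' oxygen cannot compete, so the lactone ring is closed last with C3, C4 and C7' untouched.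

Step 14
Reactants: 30 the silylated lactone
Product: 31 target, (3R,4R)-3-(4-hydroxy-3-methoxybenzyl)-4-[(R)-hydroxy(4-{[(1S,2S)-1,3-dihydroxy-1-(4-hydroxy-3-methoxyphenyl)propan-2-yl]oxy}-3-methoxyphenyl)methyl]dihydrofuran-2(3H)-one
Conditions: Bu4NF (8 equiv), AcOH (8 equiv), THF, 0 °C → rt
Reagents that add atoms: none
Why: Fluoride-mediated global desilylation buffered with acetic acid removes the TMS, the two alkyl TBS, the aryl TBS and the aryl TIPS groups without base-induced translactonisation, quinone methide formation or any reductive step, so all five stereocentres should survive.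

**Compound list**

1 | 4-(benzyloxy)-3-methoxybenzaldehyde | COc1cc(C=O)ccc1OCc1ccccc1 | starting material
2 | dimethyl succinate | COC(=O)CCC(=O)OC | starting material
3 | methyl 2-[4-(benzyloxy)-3-methoxyphenyl]-5-oxotetrahydrofuran-3-carboxylate (racemic paraconic ester lactone) | COC(=O)C1CC(=O)OC1c1ccc(OCc2ccccc2)c(OC)c1 | intermediate
4 | (E)-4-[4-(benzyloxy)-3-methoxyphenyl]-3-(methoxycarbonyl)but-3-enoic acid | COC(=O)/C(CC(=O)O)=C/c1ccc(OCc2ccccc2)c(OC)c1 | intermediate
5 | (3R)-4-[4-(benzyloxy)-3-methoxyphenyl]-3-(methoxycarbonyl)butanoic acid | COC(=O)[C@@H](CC(=O)O)Cc1ccc(OCc2ccccc2)c(OC)c1 | intermediate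
6 | (3R)-4-(4-hydroxy-3-methoxyphenyl)-3-(methoxycarbonyl)butanoic acid | COC(=O)[C@@H](CC(=O)O)Cc1ccc(O)c(OC)c1 | intermediate
7 | tert-butyldimethylsilyl (3R)-4-[4-(tert-butyldimethylsilyloxy)-3-methoxyphenyl]-3-(methoxycarbonyl)butanoate | COC(=O)[C@@H](CC(=O)O[Si](C)(C)C(C)(C)C)Cc1ccc(O[Si](C)(C)C(C)(C)C)c(OC)c1 | intermediate
8 | (3R)-4-[4-(tert-butyldimethylsilyloxy)-3-methoxyphenyl]-3-(methoxycarbonyl)butanoic acid | COC(=O)[C@@H](CC(=O)O)Cc1ccc(O[Si](C)(C)C(C)(C)C)c(OC)c1 | intermediate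
9 | (R)-4-benzyl-1,3-oxazolidin-2-one | O=C1N[C@H](Cc2ccccc2)CO1 | starting material
10 | (3R)-4-[4-(tert-butyldimethylsilyloxy)-3-methoxyphenyl]-3-(methoxycarbonyl)butanoic pivalic anhydride | COC(=O)[C@@H](CC(=O)OC(=O)C(C)(C)C)Cc1ccc(O[Si](C)(C)C(C)(C)C)c(OC)c1 | intermediate
11 | methyl (2R)-2-[4-(tert-butyldimethylsilyloxy)-3-methoxybenzyl]-4-[(4R)-4-benzyl-2-oxo-1,3-oxazolidin-3-yl]-4-oxobutanoate | COC(=O)[C@@H](CC(=O)N1[C@H](Cc2ccccc2)COC1=O)Cc1ccc(O[Si](C)(C)C(C)(C)C)c(OC)c1 | intermediate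
12 | 4-hydroxy-3-methoxybenzonitrile | COc1cc(C#N)ccc1O | starting material
13 | ethyl bromoacetate | CCOC(=O)CBr | starting material
14 | ethyl 2-(4-cyano-2-methoxyphenoxy)acetate | CCOC(=O)COc1ccc(C#N)cc1OC | intermediate
15 | vanillic acid (4-hydroxy-3-methoxybenzoic acid) | COc1cc(C(=O)O)ccc1O | starting material
16 | triisopropylsilyl 3-methoxy-4-(triisopropylsilyloxy)benzoate | COc1cc(C(=O)O[Si](C(C)C)(C(C)C)C(C)C)ccc1O[Si](C(C)C)(C(C)C)C(C)C | intermediate
17 | 3-methoxy-4-(triisopropylsilyloxy)benzoic acid | COc1cc(C(=O)O)ccc1O[Si](C(C)C)(C(C)C)C(C)C | intermediate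
18 | 3-methoxy-4-(triisopropylsilyloxy)benzoyl chloride | COc1cc(C(Cl)=O)ccc1O[Si](C(C)C)(C(C)C)C(C)C | intermediate
19 | lithium enolate of ethyl 2-(4-cyano-2-methoxyphenoxy)acetate | CCOC(O[Li])=COc1ccc(C#N)cc1OC | intermediate
20 | ethyl 2-(4-cyano-2-methoxyphenoxy)-3-[3-methoxy-4-(triisopropylsilyloxy)phenyl]-3-oxopropanoate (racemic) | CCOC(=O)C(Oc1ccc(C#N)cc1OC)C(=O)c1ccc(O[Si](C(C)C)(C(C)C)C(C)C)c(OC)c1 | intermediate
21 | ethyl (2R,3S)-2-(4-cyano-2-methoxyphenoxy)-3-hydroxy-3-[3-methoxy-4-(triisopropylsilyloxy)phenyl]propanoate | CCOC(=O)[C@H](Oc1ccc(C#N)cc1OC)[C@@H](O)c1ccc(O[Si](C(C)C)(C(C)C)C(C)C)c(OC)c1 | intermediate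
22 | 4-{[(1S,2S)-1,3-dihydroxy-1-[3-methoxy-4-(triisopropylsilyloxy)phenyl]propan-2-yl]oxy}-3-methoxybenzonitrile | OC[C@H](Oc1ccc(C#N)cc1OC)[C@@H](O)c1ccc(O[Si](C(C)C)(C(C)C)C(C)C)c(OC)c1 | intermediate
23 | 4-{[(1S,2S)-1,3-bis(tert-butyldimethylsilyloxy)-1-[3-methoxy-4-(triisopropylsilyloxy)phenyl]propan-2-yl]oxy}-3-methoxybenzonitrile | CC(C)(C)[Si](C)(C)OC[C@H](Oc1ccc(C#N)cc1OC)[C@@H](O[Si](C)(C)C(C)(C)C)c1ccc(O[Si](C(C)C)(C(C)C)C(C)C)c(OC)c1 | intermediate
24 | N-(diisobutylaluminio)aldimine of aldehyde 25 | CC(C)(C)[Si](C)(C)OC[C@H](Oc1ccc(C=N[Al](CC(C)C)CC(C)C)cc1OC)[C@@H](O[Si](C)(C)C(C)(C)C)c1ccc(O[Si](C(C)C)(C(C)C)C(C)C)c(OC)c1 | intermediate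
25 | 4-{[(1S,2S)-1,3-bis(tert-butyldimethylsilyloxy)-1-[3-methoxy-4-(triisopropylsilyloxy)phenyl]propan-2-yl]oxy}-3-methoxybenzaldehyde (ArB–CHO) | CC(C)(C)[Si](C)(C)OC[C@H](Oc1ccc(C=O)cc1OC)[C@@H](O[Si](C)(C)C(C)(C)C)c1ccc(O[Si](C(C)C)(C(C)C)C(C)C)c(OC)c1 | intermediate
26 | chloromagnesium Z-enolate of imide 11 | COC(=O)[C@H](Cc1ccc(O[Si](C)(C)C(C)(C)C)c(OC)c1)/C=C(\O[Mg]Cl)N1[C@H](Cc2ccccc2)COC1=O | intermediate
27 | chloromagnesium alkoxide of the anti aldol adduct (as 28, OMgCl in place of OSiMe3) | COC(=O)[C@H](Cc1ccc(O[Si](C)(C)C(C)(C)C)c(OC)c1)[C@H](C(=O)N1[C@H](Cc2ccccc2)COC1=O)[C@@H](O[Mg]Cl)c1ccc(O[C@@H](CO[Si](C)(C)C(C)(C)C)[C@@H](O[Si](C)(C)C(C)(C)C)c2ccc(O[Si](C(C)C)(C(C)C)C(C)C)c(OC)c2)c(OC)c1 | intermediate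
28 | methyl (2R,3S)-2-[4-(tert-butyldimethylsilyloxy)-3-methoxybenzyl]-3-[(R)-ArB(trimethylsilyloxy)methyl]-4-[(4R)-4-benzyl-2-oxo-1,3-oxazolidin-3-yl]-4-oxobutanoate | COC(=O)[C@H](Cc1ccc(O[Si](C)(C)C(C)(C)C)c(OC)c1)[C@H](C(=O)N1[C@H](Cc2ccccc2)COC1=O)[C@@H](O[Si](C)(C)C)c1ccc(O[C@@H](CO[Si](C)(C)C(C)(C)C)[C@@H](O[Si](C)(C)C(C)(C)C)c2ccc(O[Si](C(C)C)(C(C)C)C(C)C)c(OC)c2)c(OC)c1 | intermediate
29 | methyl (2R,3R,4R)-2-[4-(tert-butyldimethylsilyloxy)-3-methoxybenzyl]-3-(hydroxymethyl)-4-ArB-4-(trimethylsilyloxy)butanoate | COC(=O)[C@H](Cc1ccc(O[Si](C)(C)C(C)(C)C)c(OC)c1)[C@H](CO)[C@@H](O[Si](C)(C)C)c1ccc(O[C@@H](CO[Si](C)(C)C(C)(C)C)[C@@H](O[Si](C)(C)C(C)(C)C)c2ccc(O[Si](C(C)C)(C(C)C)C(C)C)c(OC)c2)c(OC)c1 | intermediate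
30 | (3R,4R)-3-[4-(tert-butyldimethylsilyloxy)-3-methoxybenzyl]-4-[(R)-ArB(trimethylsilyloxy)methyl]dihydrofuran-2(3H)-one | COc1cc(C[C@H]2C(=O)OC[C@@H]2[C@@H](O[Si](C)(C)C)c2ccc(O[C@@H](CO[Si](C)(C)C(C)(C)C)[C@@H](O[Si](C)(C)C(C)(C)C)c3ccc(O[Si](C(C)C)(C(C)C)C(C)C)c(OC)c3)c(OC)c2)ccc1O[Si](C)(C)C(C)(C)C | intermediate
31 | (3R,4R)-3-(4-hydroxy-3-methoxybenzyl)-4-[(R)-hydroxy(4-{[(1S,2S)-1,3-dihydroxy-1-(4-hydroxy-3-methoxyphenyl)propan-2-yl]oxy}-3-methoxyphenyl)methyl]dihydrofuran-2(3H)-one | COc1cc(C[C@H]2C(=O)OC[C@@H]2[C@@H](O)c2ccc(O[C@@H](CO)[C@@H](O)c3ccc(O)c(OC)c3)c(OC)c2)ccc1O | target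

**Step count and risks**

Total step count: 14. Longest linear sequence: 9 steps (steps 5, 7, 8, 9, 10, 11, 12, 13 and 14, from 12 to 31).

Steps most likely to fail:

Step 12. The addition may be slow or unselective, because the aldehyde is electron-rich and the enolate carries a branched β-carbon whose ester may compete for magnesium; syn adduct or the other facial isomer could then form. The fallback sets out from 25 and 11 and comes back at 28. It would make the C4–C7' bond at the ketone level and set C7' by a catalyst. Aldehyde 25 would be oxidised (NaClO2, NaH2PO4, 2-methyl-2-butene, t-BuOH–H2O) to 4-{[(1S,2S)-1,3-bis(TBS-oxy)-1-[3-methoxy-4-(TIPS-oxy)phenyl]propan-2-yl]oxy}-3-methoxybenzoic acid F1 and converted with (COCl)2 and catalytic DMF into the benzoyl chloride F2. C-Acylation of the sodium enolate of 11 (NaN(SiMe3)2, THF, −78 °C) would give the β-keto imide F3, in which C4 is set by the auxiliary and held by allylic strain. Transfer hydrogenation with [RuCl((R,R)-TsDPEN)(p-cymene)] in HCO2H–Et3N should then set C7' under catalyst control to give the β-hydroxy imide F4, and Me3SiCl with imidazole would return 28.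

Step 13. Borohydride may over-reduce the methyl ester or the new lactone, or the TMS group may be lost early so that the C7' oxygen closes on the ester. The fallback sets out from 28 and comes back at 31. It would replace the kinetic closure by a thermodynamic one. PPTS in MeOH would remove the TMS group to give the hydroxy imide F4; NaBH4 in THF–H2O, which reduces N-acyloxazolidinones but spares esters and γ-lactones, would give the dihydroxy ester F5, which may close partly to either lactone. A catalytic amount of DBU in CH2Cl2 should then equilibrate the material to the less strained 3,4-trans lactone that is acylated on the primary oxygen, the C7' alcohol F6; the alternative lactone on the C7' oxygen would be 4,5-cis. The conditions of step 14 would convert F6 into 31.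

Step 8. Diastereo- or enantiocontrol may be incomplete if epimerisation at C8'' is slow relative to reduction, or may be eroded by retro-aldol cleavage. The fallback sets out from 14 and comes back at 22. It would set both centres by an auxiliary. Saponification (LiOH, THF–H2O) would give 2-(4-cyano-2-methoxyphenoxy)acetic acid F7, and N-acylation of 9 through the mixed pivalic anhydride would give the imide F8. A dibutylboron triflate/i-Pr2NEt syn aldol with 3-methoxy-4-(triisopropylsilyloxy)benzaldehyde F9 (from vanillin, TIPSCl, imidazole) would give the syn adduct F10, and LiBH4 reduction would give diol 22.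

**Further compounds**

F1 | step 12 | 4-{[(1S,2S)-1,3-bis(tert-butyldimethylsilyloxy)-1-[3-methoxy-4-(triisopropylsilyloxy)phenyl]propan-2-yl]oxy}-3-methoxybenzoic acid | CC(C)(C)[Si](C)(C)OC[C@H](Oc1ccc(C(=O)O)cc1OC)[C@@H](O[Si](C)(C)C(C)(C)C)c1ccc(O[Si](C(C)C)(C(C)C)C(C)C)c(OC)c1
F2 | step 12 | 4-{[(1S,2S)-1,3-bis(tert-butyldimethylsilyloxy)-1-[3-methoxy-4-(triisopropylsilyloxy)phenyl]propan-2-yl]oxy}-3-methoxybenzoyl chloride | CC(C)(C)[Si](C)(C)OC[C@H](Oc1ccc(C(Cl)=O)cc1OC)[C@@H](O[Si](C)(C)C(C)(C)C)c1ccc(O[Si](C(C)C)(C(C)C)C(C)C)c(OC)c1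
F3 | step 12 | methyl (2R,3S)-2-[4-(tert-butyldimethylsilyloxy)-3-methoxybenzyl]-3-(ArB-carbonyl)-4-[(4R)-4-benzyl-2-oxo-1,3-oxazolidin-3-yl]-4-oxobutanoate | COC(=O)[C@H](Cc1ccc(O[Si](C)(C)C(C)(C)C)c(OC)c1)[C@H](C(=O)N1[C@H](Cc2ccccc2)COC1=O)C(=O)c1ccc(O[C@@H](CO[Si](C)(C)C(C)(C)C)[C@@H](O[Si](C)(C)C(C)(C)C)c2ccc(O[Si](C(C)C)(C(C)C)C(C)C)c(OC)c2)c(OC)c1
F4 | step 12 | methyl (2R,3S)-2-[4-(tert-butyldimethylsilyloxy)-3-methoxybenzyl]-3-[(R)-ArB(hydroxy)methyl]-4-[(4R)-4-benzyl-2-oxo-1,3-oxazolidin-3-yl]-4-oxobutanoate | COC(=O)[C@H](Cc1ccc(O[Si](C)(C)C(C)(C)C)c(OC)c1)[C@H](C(=O)N1[C@H](Cc2ccccc2)COC1=O)[C@@H](O)c1ccc(O[C@@H](CO[Si](C)(C)C(C)(C)C)[C@@H](O[Si](C)(C)C(C)(C)C)c2ccc(O[Si](C(C)C)(C(C)C)C(C)C)c(OC)c2)c(OC)c1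
F5 | step 13 | methyl (2R,3R,4R)-2-[4-(tert-butyldimethylsilyloxy)-3-methoxybenzyl]-4-hydroxy-3-(hydroxymethyl)-4-ArB-butanoate | COC(=O)[C@H](Cc1ccc(O[Si](C)(C)C(C)(C)C)c(OC)c1)[C@H](CO)[C@@H](O)c1ccc(O[C@@H](CO[Si](C)(C)C(C)(C)C)[C@@H](O[Si](C)(C)C(C)(C)C)c2ccc(O[Si](C(C)C)(C(C)C)C(C)C)c(OC)c2)c(OC)c1
F6 | step 13 | (3R,4R)-3-[4-(tert-butyldimethylsilyloxy)-3-methoxybenzyl]-4-[(R)-ArB(hydroxy)methyl]dihydrofuran-2(3H)-one | COc1cc(C[C@H]2C(=O)OC[C@@H]2[C@@H](O)c2ccc(O[C@@H](CO[Si](C)(C)C(C)(C)C)[C@@H](O[Si](C)(C)C(C)(C)C)c3ccc(O[Si](C(C)C)(C(C)C)C(C)C)c(OC)c3)c(OC)c2)ccc1O[Si](C)(C)C(C)(C)C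
F7 | step 8 | 2-(4-cyano-2-methoxyphenoxy)acetic acid | N#Cc1ccc(OCC(=O)O)c(OC)c1
F8 | step 8 | (R)-4-benzyl-3-[2-(4-cyano-2-methoxyphenoxy)acetyl]-1,3-oxazolidin-2-one | N#Cc1ccc(OCC(=O)N2[C@H](Cc3ccccc3)COC2=O)c(OC)c1
F9 | step 8 | 3-methoxy-4-(triisopropylsilyloxy)benzaldehyde | COc1cc(C=O)ccc1O[Si](C(C)C)(C(C)C)C(C)C
F10 | step 8 | (R)-4-benzyl-3-[(2R,3S)-2-(4-cyano-2-methoxyphenoxy)-3-hydroxy-3-[3-methoxy-4-(triisopropylsilyloxy)phenyl]propanoyl]-1,3-oxazolidin-2-one | COc1cc(C#N)ccc1O[C@@H](C(=O)N1[C@H](Cc2ccccc2)COC1=O)[C@@H](O)c1ccc(O[Si](C(C)C)(C(C)C)C(C)C)c(OC)c1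
A1 | direct plan | (5R)-5-[(1R,2S,5R)-menthyloxy]furan-2(5H)-one | O=C1O[C@@H](O[C@@H]2C[C@H](C)CC[C@H]2C(C)C)C=C1
A2 | direct plan | (3R,4R)-3-[4-(benzyloxy)-3-methoxybenzyl]-4-[bis(phenylthio)methyl]dihydrofuran-2(3H)-one | COc1cc(C[C@H]2C(=O)OC[C@@H]2C(Sc3ccccc3)Sc3ccccc3)ccc1OCc1ccccc1
A3 | direct plan | (3R,4R)-4-[4-(benzyloxy)-3-methoxybenzyl]-5-oxotetrahydrofuran-3-carbaldehyde | COc1cc(C[C@H]2C(=O)OC[C@@H]2C=O)ccc1OCc1ccccc1
A4 | direct plan | (4S,5S)-4-[4-(benzyloxy)-3-methoxyphenyl]-5-(4-bromo-2-methoxyphenoxy)-2,2-di-tert-butyl-1,3,2-dioxasilinane | COc1cc(Br)ccc1O[C@H]1CO[Si](C(C)(C)C)(C(C)(C)C)O[C@H]1c1ccc(OCc2ccccc2)c(OC)c1
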